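## Structural features

The target is a flavanone: a chroman-4-one in which benzo ring A is fused through C4a and C8a to the dihydropyranone ring C, with a 3,4-dimethoxyphenyl group (ring B) bonded to C2. Ring A carries oxygen on three adjacent carbons, methoxy at C5 and C7 and a free hydroxyl at C6, so C8 is its only unsubstituted position and the C6 oxygen must be told apart from its two neighbours. C2 is the only stereocentre (S); no neighbouring stereocentre can relay control, so its configuration has to come from a catalyst. C2 is also the fragile point: it is benzylic to the electron-rich ring B and its oxygen O1 lies β to the C4 carbonyl, so base or strong acid opens ring C by retro-oxa-Michael reaction to the 2'-hydroxychalcone and racemises it, and the C2–O1 bond is open to hydrogenolysis. The C6 phenol, para to O1 on an electron-rich ring, is easily oxidised and has to be masked during oxidative steps. The real difficulty is therefore not the skeleton but setting C2 under catalyst control and carrying it unchanged to the ketone. The key step uses the fact that the chain O1–C2–C3–C4–C4a of ring C corresponds to a phenol oxygen, the β- and α-carbons of an enal and the formyl carbon of a salicylaldehyde: ring C is closed on the finished ring A by forming O1–C2 and C3–C4, and the enal carbonyl carbon stays on C3 as a formyl group that is excised later.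

## Logic of the disconnections

11 ⇒ 10. The O–CH2Ph bond on the C6 oxygen is cut. The phenol is unmasked last because it would be oxidised when the ketone is made and would be a second nucleophile during ring construction. Nothing is lost in simplicity, and one protecting group serves the whole route. The forward step must be neutral, since base or acid would open ring C of 11, and must stop before the benzylic C2–O1 bond or the ketone is reduced.

10 ⇒ 9. The C4=O group is traced back to the C3=C4 double bond. A styrene-type alkene conjugated to ring A is what remains once C3 carries only hydrogen, and the donors of ring A together with the allylic O1 direct oxygen to C4. The gain is that no ketone has to survive the ring-forming chemistry. The forward step must oxidise a cyclic internal alkene regioselectively without ionising or activating the allylic C2 centre.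

9 ⇒ 8. A formyl group is put back on C3; forward, the C3–CHO bond is the one broken. With that substituent ring C becomes the condensation product of an enal, which opens a catalytic two-bond annulation. The forward step must remove CO from a conjugated aldehyde at a temperature low enough that the 2H-chromene does not open electrocyclically.

8 ⇒ 6 + 7. O1–C2 and C3–C4 are cut, the C3=C4 double bond coming from dehydration. The cut divides the molecule into a ring A piece and a ring B piece of similar size and creates ring C and the stereocentre in one operation. The forward step must deliver O1 to one face of the β-carbon of 7 and close onto a hindered, deactivated aldehyde; 6 must carry exactly one free hydroxyl.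

6 ⇒ 4 (through 5). The C4a–C4 bond between ring A and the formyl carbon is cut. The oxygen that becomes O1 directs a one-carbon electrophile to its ortho position, and because 4 is symmetric both ortho positions are the same carbon. The gain is a simple, symmetric trioxygenated phenol. The forward step must be strictly ortho-selective and stop after one formylation.

4 ⇒ 2 (through 3). The aryl C–O bond of the phenol is traced back to an aryl–CHO carbon–carbon bond. The oxygen pattern of 4 is not available in cheap feedstock with a hydroxyl at that position, whereas the aldehyde is. The forward step needs migration of the aryl group, not of hydride, onto the peracid oxygen.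

2 ⇒ 1. The O–benzyl bond is cut. 1 already holds the three adjacent oxygens of ring A with the central one as the only free hydroxyl, so the differentiation of C6 from C5 and C7 is bought, not made. The forward step must alkylate a phenol flanked by two methoxy groups.

## Other disconnections considered

Alternative 1: Ring A is built last by cutting C4a–C5.
- Forward step: the keto ester ethyl 2-(benzyloxy)-4-[(2S)-2-(3,4-dimethoxyphenyl)-4-oxo-3,4-dihydro-2H-pyran-6-yl]-3-oxobutanoate A2, which already holds ring C and the stereocentre, would be deprotonated at the side-chain methylene (future C8). The extended dienolate of A2 would attack the ester carbon through C4a in a Claisen closure, the ethoxy group would leave and enolisation would aromatise ring A, giving (2S)-6-(benzyloxy)-2-(3,4-dimethoxyphenyl)-5,7-dihydroxychroman-4-one A1.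
- In favour: the oxygen pattern of ring A is written into the chain of A2, the C4 ketone is present throughout, no transition metal is needed, and the stereocentre could come from a dependable catalytic asymmetric hetero-Diels–Alder reaction that builds the dihydropyranone ring.
- Against: A1 has free hydroxyls at C5 and C7 that would both have to be methylated under base, the very conditions that open ring C and racemise C2, and the chelated C5 hydroxyl alkylates slowly. The cyclisation needs a polyanion, because the most acidic proton of A2 is the one between ketone and ester, and that strong base also threatens the 2-aryl-dihydropyranone by β-elimination of O1. A2 needs its own multi-step assembly, so a ring that can be bought correctly oxygenated as 1 would be rebuilt atom by atom.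
- Comparison: on structure the alternative is the better plan in one respect, since it needs neither formyl excision nor a late oxidation at C4, and it equals the chosen plan in regiochemical certainty for ring A. On mechanism it exposes the stereocentre to strong base twice, where the chosen plan uses near-neutral catalysis. On step economy it is clearly longer.

Alternative 2: The C3=C4 bond is cut.
- Forward step: the diene tert-butyl({1-[3-(benzyloxy)-6-{[(1S)-1-(3,4-dimethoxyphenyl)prop-2-en-1-yl]oxy}-2,4-dimethoxyphenyl]ethenyl}oxy)dimethylsilane A4 would undergo ring-closing metathesis with the second-generation Grubbs catalyst. In A4 the internal vinyl carbon is joined to the silyl enol ether carbon, the two terminal CH2 groups are extruded as ethylene, and the product would be (2S)-6-(benzyloxy)-4-[(tert-butyldimethylsilyl)oxy]-2-(3,4-dimethoxyphenyl)-5,7-dimethoxy-2H-chromene A3.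
- In favour: A3 is a silyl enol ether, so one mild desilylation would give 10 directly. Metathesis of silyl enol ethers to cyclic enol ethers is established, and the stereocentre of A4 is not a reacting atom in the ring closure.
- Against: the stereocentre of A4 would have to be made by forming an aryl ether at a carbon that is both benzylic (to an electron-rich ring) and allylic, with a hydrogen-bonded, doubly ortho-flanked ortho-acetylphenol as the nucleophile. Ionisation with loss of configuration, SN2' leakage to the linear regioisomer and aromatic Claisen rearrangement to C8 are all plausible. The 1,1-disubstituted silyl enol ether of A4 sits between two ortho substituents, so metathesis should be slow, and Ru–H species formed from the catalyst can isomerise the allyl ether of A4.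
- Comparison: on structure the alternative equals the chosen plan in keeping ring A intact, and is better in having the C4 oxygen in place from the start. A3 is itself a 2H-chromene, so it shares the electrocyclic lability of 8 and 9; on that point the two are equal. On mechanism the chosen plan sets C2 by a catalyst-controlled conjugate addition with close precedent, whereas the alternative relies on a substitution that is weak for this substrate class. On step economy the alternative has the better endgame (one step from A3 to 10 against two from 8) but is about two steps longer overall.

Alternative 3: C2–C3 and C4–C4a are cut.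
- Forward step: the racemic mixed acetal 2-(benzyloxy)-5-[(3,4-dimethoxyphenyl)(methoxy)methoxy]-1,3-dimethoxybenzene A6, made from 4, would be ionised by a confined chiral Brønsted acid to an O-aryl oxocarbenium ion held in the chiral anion. The ketene acetal 1,1-diethoxyethene A7 would add through its CH2 carbon to C2, and the dialkoxycarbenium ion so formed at C4 would be captured by the ortho carbon C4a, giving the ketal (2S)-6-(benzyloxy)-4,4-diethoxy-2-(3,4-dimethoxyphenyl)-5,7-dimethoxychroman A5. Mild hydrolysis of A5 would give 10.
- In favour: it is the most convergent plan, it shares 4 with the chosen route, it is enantioconvergent from the racemic A6, both ortho positions of the aryloxy ring are equivalent, and C4 arrives in A5 at the ketone oxidation level with no auxiliary carbon to remove.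
- Against: in A6 the aryloxy group is the better leaving group, so ionisation may expel 4 and leave the wrong oxocarbenium ion, after which the free phenol can be C-alkylated. A7 is readily protonated and oligomerised by strong acid. A dialkoxycarbenium ion normally collapses by loss of an alkyl group to an open-chain ester, not by attack of an arene, and closure to A5 would create a fully substituted ketal carbon next to the C5 methoxy group. The sequence is not known as a whole.
- Comparison: on structure and step economy the alternative is the better plan on paper (about six steps, no excision, no oxidation). On mechanism it stacks two selectivities without close precedent in one ion-pair-controlled step, whereas the chosen plan rests on a known aminocatalytic domino reaction; that difference in reliability decides for the chosen plan.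

Key step: step 4

Remark on the chemistry: the (S)-catalyst is assigned by the accepted shielding model for diarylprolinol silyl ethers (attack anti to the CAr2OSiR3 group of the E, s-trans iminium ion); should the sense of induction prove opposite, the (R)-catalyst would be used with nothing else changed.

## Route

Step 1
Reactants: 1 syringaldehyde (4-hydroxy-3,5-dimethoxybenzaldehyde)
Product: 2 4-(benzyloxy)-3,5-dimethoxybenzaldehyde
Conditions: BnBr, K2CO3, DMF, 60 °C
Reagents that add atoms: benzyl bromide, BrCc1ccccc1
Why: Williamson ether synthesis; the phenol is hindered by two methoxy groups but acidic (para-formyl), and its potassium salt in DMF should displace bromide from the reactive benzylic halide cleanly, the aldehyde being inert to these conditions.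

Step 2
Reactants: 2 4-(benzyloxy)-3,5-dimethoxybenzaldehyde
Product: 4 4-(benzyloxy)-3,5-dimethoxyphenol, via 4-(benzyloxy)-3,5-dimethoxyphenyl formate 3 (not isolated)
Conditions: mCPBA, CH2Cl2, 0 °C to rt; aq. NaHCO3 wash; then K2CO3 (cat.), MeOH, rt
Reagents that add atoms: 3-chloroperoxybenzoic acid (mCPBA), OOC(=O)c1cccc(Cl)c1
Why: Baeyer–Villiger oxidation in its Dakin form; the peracid adds to the aldehyde and the electron-rich aryl group should migrate in preference to hydride to give formate 3, which base-catalysed methanolysis cleaves to the phenol while benzyl and methyl ethers are untouched.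

Step 3
Reactants: 4 4-(benzyloxy)-3,5-dimethoxyphenol
Product: 6 3-(benzyloxy)-6-hydroxy-2,4-dimethoxybenzaldehyde, via 4-(benzyloxy)-2-(hydroxymethyl)-3,5-dimethoxyphenol 5 (not isolated)
Conditions: MgCl2, Et3N, (CH2O)n, MeCN, reflux; then 1 M HCl
Reagents that add atoms: formaldehyde (as paraformaldehyde), C=O
Why: Casnati–Skattebøl ortho-formylation; the chloromagnesium phenoxide ArOMgCl delivers coordinated formaldehyde to the ortho carbon only, and the salicyl alcohol 5 is oxidised in the flask by Oppenauer-type hydride transfer to a second formaldehyde. The two ortho positions of 4 are equivalent, so one regioisomer is possible, and chelation of the product should hold back a second formylation.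

Step 4
Reactants: 6 3-(benzyloxy)-6-hydroxy-2,4-dimethoxybenzaldehyde; 7 (E)-3,4-dimethoxycinnamaldehyde [(2E)-3-(3,4-dimethoxyphenyl)prop-2-enal], 1.5 equiv
Product: 8 (2R)-6-(benzyloxy)-2-(3,4-dimethoxyphenyl)-5,7-dimethoxy-2H-chromene-3-carbaldehyde
Conditions: (S)-2-[diphenyl(trimethylsilyloxy)methyl]pyrrolidine (20 mol %), 2-nitrobenzoic acid (20 mol %), 4 Å MS, toluene, rt, dark
Reagents that add atoms: none
Why: Condensation of the secondary amine with 7, helped by the acid co-catalyst, gives an E-configured, s-trans iminium ion whose β-carbon is the electrophile. The phenol oxygen of 6 adds there (oxa-Michael, forming O1–C2), the enamine so produced attacks the neighbouring formyl group through C3 (aldol, forming C3–C4), and loss of water with hydrolysis releases 8 and the catalyst. The closest known reaction type is the diarylprolinol silyl ether-catalysed domino oxa-Michael–aldol condensation of salicylaldehydes with cinnamaldehydes to 2-aryl-2H-chromene-3-carbaldehydes. Ring C closes in the aldol event, a 6-(enolexo)-exo-trig cyclisation. The C2 stereocentre is under catalyst control: the C(Ph)2OSiMe3 group of the (S)-pyrrolidine covers the Re face of the β-carbon, so O1 should enter from the Si face, which is (2R) in 8 because the formyl-bearing C3 outranks the aryl group, and is the spatial arrangement of the (2S) target. Because the conjugate addition is reversible and closure onto the electron-rich, doubly ortho-substituted aldehyde is slow, acid co-catalyst, molecular sieves and an excess of 7 are used to drive the dehydration, at room temperature and in the dark so that 8 cannot racemise by ring opening. Chemoselectivity rests on the substrate: 6 has a single free hydroxyl, placed ortho to the only aldehyde that can close a six-membered ring, and 7 has no γ-hydrogen and so cannot react through a dienamine.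

Step 5
Reactants: 8 (2R)-6-(benzyloxy)-2-(3,4-dimethoxyphenyl)-5,7-dimethoxy-2H-chromene-3-carbaldehyde
Product: 9 (2S)-6-(benzyloxy)-2-(3,4-dimethoxyphenyl)-5,7-dimethoxy-2H-chromene
Conditions: RhCl(PPh3)3 (1.1 equiv), degassed toluene, 80 °C, dark
Reagents that add atoms: none
Why: Tsuji–Wilkinson decarbonylation; monovalent rhodium inserts into the formyl C–H bond, CO de-inserts and C–H reductive elimination leaves hydrogen on C3 with the double bond in place, the CO ending in RhCl(CO)(PPh3)2. The complex is used stoichiometrically so that the temperature can stay well below that of catalytic variants, which together with exclusion of light guards C2 against electrocyclic ring opening. The descriptor changes from R to S only because C3 loses its formyl group.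

Step 6
Reactants: 9 (2S)-6-(benzyloxy)-2-(3,4-dimethoxyphenyl)-5,7-dimethoxy-2H-chromene
Product: 10 (2S)-6-(benzyloxy)-2-(3,4-dimethoxyphenyl)-5,7-dimethoxychroman-4-one
Conditions: PdCl2 (20 mol %), CuCl (1 equiv), O2 (1 atm), DMF–H2O (7:1), rt to 40 °C, dark
Reagents that add atoms: water, O
Why: Tsuji–Wacker oxidation; water should attack the alkene bound to divalent palladium at C4, where positive charge is stabilised by ring A (oxygen on both ortho carbons and the para carbon) and which is remote from the electron-withdrawing allylic oxygen O1, and β-hydride elimination with tautomerisation gives the C4 ketone while CuCl and O2 reoxidise the palladium. The near-neutral medium should leave C2, the benzyl ether and the methyl ethers untouched.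

Step 7
Reactants: 10 (2S)-6-(benzyloxy)-2-(3,4-dimethoxyphenyl)-5,7-dimethoxychroman-4-one
Product: 11 (2S)-2-(3,4-dimethoxyphenyl)-6-hydroxy-5,7-dimethoxychroman-4-one
Conditions: H2 (1 atm), 10% Pd/C, EtOAc, rt
Reagents that add atoms: none
Why: Hydrogenolysis of the aryl benzyl ether over Pd/C under neutral conditions, chosen because base or acid would racemise the flavanone through the 2'-hydroxychalcone. The reaction is stopped after one equivalent of H2 so that the benzylic C2–O1 bond and the electron-rich aryl ketone are spared.

## Compound list

1 | syringaldehyde (4-hydroxy-3,5-dimethoxybenzaldehyde) | COc1cc(C=O)cc(OC)c1O | starting material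
2 | 4-(benzyloxy)-3,5-dimethoxybenzaldehyde | COc1cc(C=O)cc(OC)c1OCc1ccccc1 | intermediate
3 | 4-(benzyloxy)-3,5-dimethoxyphenyl formate | COc1cc(OC=O)cc(OC)c1OCc1ccccc1 | intermediate
4 | 4-(benzyloxy)-3,5-dimethoxyphenol | COc1cc(O)cc(OC)c1OCc1ccccc1 | intermediate
5 | 4-(benzyloxy)-2-(hydroxymethyl)-3,5-dimethoxyphenol | COc1cc(O)c(CO)c(OC)c1OCc1ccccc1 | intermediate
6 | 3-(benzyloxy)-6-hydroxy-2,4-dimethoxybenzaldehyde | COc1cc(O)c(C=O)c(OC)c1OCc1ccccc1 | intermediate
7 | (E)-3,4-dimethoxycinnamaldehyde [(2E)-3-(3,4-dimethoxyphenyl)prop-2-enal] | COc1ccc(/C=C/C=O)cc1OC | starting material
8 | (2R)-6-(benzyloxy)-2-(3,4-dimethoxyphenyl)-5,7-dimethoxy-2H-chromene-3-carbaldehyde | COc1ccc([C@@H]2C(C=O)=Cc3c(cc(OC)c(OCc4ccccc4)c3OC)O2)cc1OC | intermediate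
9 | (2S)-6-(benzyloxy)-2-(3,4-dimethoxyphenyl)-5,7-dimethoxy-2H-chromene | COc1ccc([C@@H]2C=Cc3c(cc(OC)c(OCc4ccccc4)c3OC)O2)cc1OC | intermediate
10 | (2S)-6-(benzyloxy)-2-(3,4-dimethoxyphenyl)-5,7-dimethoxychroman-4-one | COc1ccc([C@@H]2CC(=O)c3c(cc(OC)c(OCc4ccccc4)c3OC)O2)cc1OC | intermediate
11 | (2S)-2-(3,4-dimethoxyphenyl)-6-hydroxy-5,7-dimethoxychroman-4-one | COc1ccc([C@@H]2CC(=O)c3c(cc(OC)c(O)c3OC)O2)cc1OC | target

## Step count and least certain steps

Total: 7 steps. Longest linear sequence: 7 steps (1 to 11); 7 is bought and enters at step 4.

Step 4 (key step).
- What may go wrong: the conjugate addition of the phenol is reversible and closure onto the hindered, electron-rich aldehyde is slow. Conversion may stall, and enantiomeric purity may leak away through the reversible first step or through a background cyclisation that does not pass through the chiral iminium ion; poor facial selectivity is the concern.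
- Fallback, from 6 back to the route at 10, setting C2 by asymmetric conjugate addition instead: 6 is treated with MeMgBr (THF, 0 °C) to give 4-(benzyloxy)-2-(1-hydroxyethyl)-3,5-dimethoxyphenol F1, which MnO2 (CH2Cl2) oxidises to 1-[3-(benzyloxy)-6-hydroxy-2,4-dimethoxyphenyl]ethan-1-one F2. Condensation with N,N-dimethylformamide dimethyl acetal (toluene, 90 °C) gives (2E)-1-[3-(benzyloxy)-6-hydroxy-2,4-dimethoxyphenyl]-3-(dimethylamino)prop-2-en-1-one F3, and acid (HCl, CH2Cl2) closes it to 6-(benzyloxy)-5,7-dimethoxy-4H-chromen-4-one F4. Enantioselective conjugate addition of 3,4-dimethoxyphenylboronic acid to F4, catalysed by Pd(OCOCF3)2 with the enantiomer of 4-tert-butyl-2-(pyridin-2-yl)-4,5-dihydrooxazole that leads to the (2S) product (NH4PF6, H2O, 1,2-dichloroethane, 60 °C), a known way to flavanones from chromones, would give 10.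

Step 5.
- What may go wrong: oxidative addition into the formyl C–H bond of a conjugated, electron-rich, hindered aldehyde may be too slow at 80 °C. If the temperature is raised, enantiomeric purity may be lost by thermal 6π-electrocyclic ring opening and reclosure, and Rh–H intermediates may move the double bond into conjugation with O1, which destroys C2.
- Fallback, from 8 back to the route at 10, without decarbonylation or heating: Luche reduction (NaBH4, CeCl3·7H2O, MeOH, 0 °C) gives [(2R)-6-(benzyloxy)-2-(3,4-dimethoxyphenyl)-5,7-dimethoxy-2H-chromen-3-yl]methanol F5. Mukaiyama hydration (Co(acac)2 cat., PhSiH3, O2, THF–i-PrOH, rt, reductive work-up) places hydrogen on C3 and oxygen on C4 through the benzylic radical and gives (2S)-6-(benzyloxy)-2-(3,4-dimethoxyphenyl)-3-(hydroxymethyl)-5,7-dimethoxychroman-4-ol F6 as a mixture of epimers at C3 and C4, which is of no consequence. Dess–Martin periodinane (NaHCO3, CH2Cl2) oxidises both hydroxyls to (2S)-6-(benzyloxy)-2-(3,4-dimethoxyphenyl)-5,7-dimethoxy-4-oxochromane-3-carbaldehyde F7. Brief retro-Claisen deformylation (K2CO3 cat., MeOH, 0 °C) then gives 10; the exposure to base is kept short to protect C2.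

Step 6.
- What may go wrong: the regiochemistry of hydroxypalladation may leak towards oxygen on C3, because palladium is stabilised at a benzylic carbon and simple aryl-conjugated internal alkenes often oxidise that way; here the electron-rich ring A and the allylic O1 are counted on to override this. Palladium may also activate the allylic C2–H bond, or zerovalent palladium formed in the cycle may ionise the allylic C2–O1 bond; either would cost configuration or lead to aromatisation of ring C. Hydroxypalladation of a cyclic internal alkene may be slow, and CuCl2 formed in the cycle may chlorinate ring A at C8.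
- Fallback, from 9 back to the route at 10, by hydrogen-atom-transfer hydration in place of nucleopalladation, so that the regiochemistry is set by the stability of the C4 benzylic radical: Mukaiyama hydration of 9 (Co(acac)2 cat., PhSiH3, O2, THF–i-PrOH, 0 °C to rt) should give (2S)-6-(benzyloxy)-2-(3,4-dimethoxyphenyl)-5,7-dimethoxychroman-4-ol F8 as a mixture of C4 epimers. Dess–Martin periodinane (NaHCO3, CH2Cl2, rt) then oxidises F8 to 10.

## Further compounds

F1 | step 4 | 4-(benzyloxy)-2-(1-hydroxyethyl)-3,5-dimethoxyphenol | COc1cc(O)c(C(C)O)c(OC)c1OCc1ccccc1
F2 | step 4 | 1-[3-(benzyloxy)-6-hydroxy-2,4-dimethoxyphenyl]ethan-1-one | COc1cc(O)c(C(C)=O)c(OC)c1OCc1ccccc1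
F3 | step 4 | (2E)-1-[3-(benzyloxy)-6-hydroxy-2,4-dimethoxyphenyl]-3-(dimethylamino)prop-2-en-1-one | COc1cc(O)c(C(=O)/C=C/N(C)C)c(OC)c1OCc1ccccc1
F4 | step 4 | 6-(benzyloxy)-5,7-dimethoxy-4H-chromen-4-one | COc1cc2occc(=O)c2c(OC)c1OCc1ccccc1
F5 | step 5 | [(2R)-6-(benzyloxy)-2-(3,4-dimethoxyphenyl)-5,7-dimethoxy-2H-chromen-3-yl]methanol | COc1ccc([C@@H]2C(CO)=Cc3c(cc(OC)c(OCc4ccccc4)c3OC)O2)cc1OC
F6 | step 5 | (2S)-6-(benzyloxy)-2-(3,4-dimethoxyphenyl)-3-(hydroxymethyl)-5,7-dimethoxychroman-4-ol (C3 and C4 epimers) | COc1ccc([C@@H]2C(CO)C(O)c3c(cc(OC)c(OCc4ccccc4)c3OC)O2)cc1OC
F7 | step 5 | (2S)-6-(benzyloxy)-2-(3,4-dimethoxyphenyl)-5,7-dimethoxy-4-oxochromane-3-carbaldehyde | COc1ccc([C@@H]2C(C=O)C(=O)c3c(cc(OC)c(OCc4ccccc4)c3OC)O2)cc1OC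
F8 | step 6 | (2S)-6-(benzyloxy)-2-(3,4-dimethoxyphenyl)-5,7-dimethoxychroman-4-ol (C4 epimers) | COc1ccc([C@@H]2CC(O)c3c(cc(OC)c(OCc4ccccc4)c3OC)O2)cc1OC
A1 | alternative 1 | (2S)-6-(benzyloxy)-2-(3,4-dimethoxyphenyl)-5,7-dihydroxychroman-4-one | COc1ccc([C@@H]2CC(=O)c3c(cc(O)c(OCc4ccccc4)c3O)O2)cc1OC
A2 | alternative 1 | ethyl 2-(benzyloxy)-4-[(2S)-2-(3,4-dimethoxyphenyl)-4-oxo-3,4-dihydro-2H-pyran-6-yl]-3-oxobutanoate | CCOC(=O)C(OCc1ccccc1)C(=O)CC1=CC(=O)C[C@@H](c2ccc(OC)c(OC)c2)O1
A3 | alternative 2 | (2S)-6-(benzyloxy)-4-[(tert-butyldimethylsilyl)oxy]-2-(3,4-dimethoxyphenyl)-5,7-dimethoxy-2H-chromene | COc1ccc([C@@H]2C=C(O[Si](C)(C)C(C)(C)C)c3c(cc(OC)c(OCc4ccccc4)c3OC)O2)cc1OC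
A4 | alternative 2 | tert-butyl({1-[3-(benzyloxy)-6-{[(1S)-1-(3,4-dimethoxyphenyl)prop-2-en-1-yl]oxy}-2,4-dimethoxyphenyl]ethenyl}oxy)dimethylsilane | COc1ccc([C@H](C=C)Oc2cc(OC)c(OCc3ccccc3)c(OC)c2C(=C)O[Si](C)(C)C(C)(C)C)cc1OC
A5 | alternative 3 | (2S)-6-(benzyloxy)-4,4-diethoxy-2-(3,4-dimethoxyphenyl)-5,7-dimethoxychroman | COc1ccc([C@@H]2CC(OCC)(OCC)c3c(cc(OC)c(OCc4ccccc4)c3OC)O2)cc1OC
A6 | alternative 3 | 2-(benzyloxy)-5-[(3,4-dimethoxyphenyl)(methoxy)methoxy]-1,3-dimethoxybenzene (racemic) | COc1ccc(C(OC)Oc2cc(OC)c(OCc3ccccc3)c(OC)c2)cc1OC
A7 | alternative 3 | 1,1-diethoxyethene | C=C(OCC)OCC
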